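**Plan**

1. Retrosynthesis: with the eight phenols masked as benzyl ethers and both 3-OH groups taken back to C3=C4 alkenes, the C3–C4 bonds of ring C (upper flavan, rings A/C/B) and ring F (lower flavan, rings D/F/E) are cut first, then both O1–C2 bonds, then the C6'(ring B)–C6(ring D) biaryl bond.
2. Enabling feature: each pyran ring is a benzo-fused six-membered ether O1–C2–C3–C4–C4a–C8a that can carry a C3=C4 double bond, and each 3-OH is trans to the C2 aryl group, so it can be delivered from C2 by hydroboration.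
3. Forward: a Suzuki coupling joins ring D to ring B; the ring D phenol lies para to the biaryl bond, so its two ortho positions are equivalent and it takes up its vinyl group without a regiochemical choice; two allylic etherifications then attach ring E and ring A as 1-arylallyl ethers.
4. Rings C and F close together by double ring-closing metathesis; double hydroboration–oxidation and hydrogenolysis of the eight benzyl ethers finish the synthesis.
5. Stereochemistry: both C2 centres are set by an iridium–phosphoramidite catalyst in the etherifications; both C3 centres are relayed from C2 by anti hydroboration.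

Key step: step 17

Ligand: L = (Sa,Sc,Sc)-O,O'-(1,1'-binaphthyl-2,2'-diyl)-N,N-bis[1-(2-methoxyphenyl)ethyl]phosphoramidite.
Assumption 1: the sense of induction of L is taken as that of the parent cinnamyl carbonate/phenoxide reaction, leading to the (S)-ethers; if the hindered substrates respond in the opposite sense, the (Ra,Rc,Rc) ligand is used instead.
Assumption 2: the target carries no axial descriptor, so the tri-ortho-substituted biaryl axis is treated as stereochemically undefined and any rotamers of intermediates are carried on together.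
Descriptor note: the carbons that become C2 are (S) in 18–21 and (R) in 23 and 24; this is a change of CIP priorities only, not of spatial arrangement.

**Route**

Step 1
Reactants: 1 3,4-bis(benzyloxy)benzaldehyde
Product: 2 ethyl (E)-3-[3,4-bis(benzyloxy)phenyl]prop-2-enoate
Conditions: (EtO)2P(O)CH2CO2Et, NaH, THF, 0 °C → rt
Reagents that add atoms: triethyl phosphonoacetate, CCOC(=O)CP(=O)(OCC)OCC
Why: Horner–Wadsworth–Emmons olefination of an aryl aldehyde with a stabilised phosphonate anion should give the (E)-cinnamate.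

Step 2
Reactants: 2 ethyl (E)-3-[3,4-bis(benzyloxy)phenyl]prop-2-enoate
Product: 3 (E)-3-[3,4-bis(benzyloxy)phenyl]prop-2-en-1-ol
Conditions: i-Bu2AlH, CH2Cl2, −78 °C; Rochelle salt work-up
Reagents that add atoms: none
Why: DIBAL 1,2-reduction of an enoate to the allylic alcohol at low temperature leaves the alkene and the benzyl ethers untouched.

Step 3
Reactants: 3 (E)-3-[3,4-bis(benzyloxy)phenyl]prop-2-en-1-ol
Product: 4 (E)-3-[3,4-bis(benzyloxy)phenyl]prop-2-enyl methyl carbonate
Conditions: ClCO2Me, pyridine, CH2Cl2, 0 °C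
Reagents that add atoms: methyl chloroformate, COC(=O)Cl
Why: Acylation of the primary allylic alcohol with a chloroformate gives the linear carbonate that serves as leaving group in the iridium-catalysed step.

Step 4
Reactants: 5 3,5-bis(benzyloxy)phenol
Product: 6 2,4-bis(benzyloxy)-6-hydroxybenzaldehyde
Conditions: (CH2O)n, MgCl2, Et3N, MeCN, reflux
Reagents that add atoms: paraformaldehyde (as formaldehyde), C=O
Why: In the magnesium-mediated ortho-formylation of phenols (Casnati–Skattebøl) the magnesium phenoxide delivers formaldehyde to an ortho carbon only, the two ortho positions of 5 are equivalent, and a second formaldehyde oxidises the salicyl alkoxide to the aldehyde.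

Step 5
Reactants: 6 2,4-bis(benzyloxy)-6-hydroxybenzaldehyde
Product: 7 3,5-bis(benzyloxy)-2-ethenylphenol
Conditions: Ph3PCH3Br (2.5 equiv), KOt-Bu (2.5 equiv), THF, 0 °C → rt; base-washed silica, product kept cold
Reagents that add atoms: methyltriphenylphosphonium bromide, C[P+](c1ccccc1)(c1ccccc1)c1ccccc1.[Br-]
Why: Wittig methylenation with excess ylide (one equivalent is spent on the phenol) is the standard way from salicylaldehydes to 2-vinylphenols, and the acid-sensitive electron-rich product is handled without acid.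

Step 6
Reactants: 5 3,5-bis(benzyloxy)phenol
Product: 8 [3,5-bis(benzyloxy)phenoxy]tri(propan-2-yl)silane
Conditions: i-Pr3SiCl, imidazole, DMF, rt
Reagents that add atoms: chlorotri(propan-2-yl)silane, CC(C)[Si](Cl)(C(C)C)C(C)C
Why: Silylation of the phenol installs a bulky group that resists butyllithium, does not direct metalation and shields its own ortho positions.

Step 7
Reactants: 8 [3,5-bis(benzyloxy)phenoxy]tri(propan-2-yl)silane
Product: 10 2-[2,6-bis(benzyloxy)-4-(triisopropylsilyloxy)phenyl]-4,4,5,5-tetramethyl-1,3,2-dioxaborolane, via aryllithium 9 (not isolated)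
Conditions: n-BuLi, Et2O/hexane, 0 °C → rt; then i-PrOBpin, −78 °C → rt
Reagents that add atoms: 2-isopropoxy-4,4,5,5-tetramethyl-1,3,2-dioxaborolane, CC(C)OB1OC(C)(C)C(C)(C)O1
Why: Directed ortho-metalation removes the proton flanked by both benzyloxy groups (doubly coordinated and most acidic, and favoured in the weakly polar medium over benzylic deprotonation), and the aryllithium is trapped by the borate to give the pinacol boronate.

Step 8
Reactants: 1 3,4-bis(benzyloxy)benzaldehyde
Product: 11 4,5-bis(benzyloxy)-2-bromobenzaldehyde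
Conditions: Br2, NaOAc, AcOH, rt
Reagents that add atoms: bromine, BrBr
Why: Electrophilic aromatic bromination should occur para to the 3-benzyloxy group, as with veratraldehyde, while the acetate buffer keeps HBr from cleaving the benzyl ethers.

Step 9
Reactants: 11 4,5-bis(benzyloxy)-2-bromobenzaldehyde
Product: 12 ethyl (E)-3-[4,5-bis(benzyloxy)-2-bromophenyl]prop-2-enoate
Conditions: (EtO)2P(O)CH2CO2Et, NaH, THF, 0 °C → rt
Reagents that add atoms: triethyl phosphonoacetate, CCOC(=O)CP(=O)(OCC)OCC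
Why: Horner–Wadsworth–Emmons olefination gives the (E)-cinnamate and leaves the aryl bromide for the cross-coupling.

Step 10
Reactants: 12 ethyl (E)-3-[4,5-bis(benzyloxy)-2-bromophenyl]prop-2-enoate; 10 2-[2,6-bis(benzyloxy)-4-(triisopropylsilyloxy)phenyl]-4,4,5,5-tetramethyl-1,3,2-dioxaborolane
Product: 14 ethyl (E)-3-{4,5-bis(benzyloxy)-2-[2,6-bis(benzyloxy)-4-hydroxyphenyl]phenyl}prop-2-enoate, via biaryl silyl ether 13 (not isolated)
Conditions: Pd(OAc)2 (3 mol%), SPhos (6 mol%), K3PO4, toluene/H2O, 90 °C; then Bu4NF, THF, rt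
Reagents that add atoms: none
Why: Suzuki–Miyaura coupling with the bulky electron-rich biarylphosphine SPhos, the established ligand for 2,6-dialkoxyarylboron partners and tri-ortho-substituted biaryls, forms the C6'–C6 bond, and fluoride then completes a desilylation that the aqueous base is expected to begin anyway.

Step 11
Reactants: 14 ethyl (E)-3-{4,5-bis(benzyloxy)-2-[2,6-bis(benzyloxy)-4-hydroxyphenyl]phenyl}prop-2-enoate
Product: 15 ethyl (E)-3-{4,5-bis(benzyloxy)-2-[2,6-bis(benzyloxy)-3-formyl-4-hydroxyphenyl]phenyl}prop-2-enoate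
Conditions: (CH2O)n, MgCl2, Et3N, MeCN, reflux
Reagents that add atoms: paraformaldehyde (as formaldehyde), C=O
Why: The same magnesium-mediated ortho-formylation applies, since the position para to the hydroxyl is the biaryl carbon, the two ortho positions are equivalent by the local symmetry of ring D, and the deactivated salicylaldehyde should not react a second time.

Step 12
Reactants: 15 ethyl (E)-3-{4,5-bis(benzyloxy)-2-[2,6-bis(benzyloxy)-3-formyl-4-hydroxyphenyl]phenyl}prop-2-enoate
Product: 16 ethyl (E)-3-{4,5-bis(benzyloxy)-2-[2,6-bis(benzyloxy)-3-ethenyl-4-hydroxyphenyl]phenyl}prop-2-enoate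
Conditions: Ph3PCH3Br, KOt-Bu, THF, −20 → 0 °C, ylide added in portions until 15 is consumed
Reagents that add atoms: methyltriphenylphosphonium bromide, C[P+](c1ccccc1)(c1ccccc1)c1ccccc1.[Br-]
Why: Wittig methylenation of an aldehyde is much faster than conjugate addition of the non-stabilised ylide to the electron-rich cinnamate, so controlled dosing at low temperature should give the 2-vinylphenol with the enoate intact.

Step 13
Reactants: 16 ethyl (E)-3-{4,5-bis(benzyloxy)-2-[2,6-bis(benzyloxy)-3-ethenyl-4-hydroxyphenyl]phenyl}prop-2-enoate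
Product: 17 (E)-3-{4,5-bis(benzyloxy)-2-[2,6-bis(benzyloxy)-3-ethenyl-4-hydroxyphenyl]phenyl}prop-2-en-1-ol
Conditions: i-Bu2AlH (excess), CH2Cl2, −78 → 0 °C; Rochelle salt work-up
Reagents that add atoms: none
Why: DIBAL 1,2-reduction of the cinnamate is carried out here, before any Lewis-acid-labile 1-arylallyl ether is present in the molecule.

Step 14
Reactants: 17 (E)-3-{4,5-bis(benzyloxy)-2-[2,6-bis(benzyloxy)-3-ethenyl-4-hydroxyphenyl]phenyl}prop-2-en-1-ol; 4 (E)-3-[3,4-bis(benzyloxy)phenyl]prop-2-enyl methyl carbonate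
Product: 18 (E)-3-{4,5-bis(benzyloxy)-2-[2,6-bis(benzyloxy)-4-{(1S)-1-[3,4-bis(benzyloxy)phenyl]prop-2-enyloxy}-3-ethenylphenyl]phenyl}prop-2-en-1-ol
Conditions: [Ir(cod)Cl]2 (2 mol%), L (4 mol%), pre-activated with n-PrNH2; K3PO4, THF, 50 °C
Reagents that add atoms: none
Why: In this iridium-catalysed branched-selective asymmetric allylic etherification of a phenol, the cyclometalated iridium–phosphoramidite complex ionises 4 to an allyliridium species that the phenoxide of 17 attacks through oxygen at the aryl-bearing terminus on the face fixed by L, setting the (S) centre that becomes C2 of ring F, while the neutral primary alcohol is too weak a nucleophile to compete.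

Step 15
Reactants: 18 (E)-3-{4,5-bis(benzyloxy)-2-[2,6-bis(benzyloxy)-4-{(1S)-1-[3,4-bis(benzyloxy)phenyl]prop-2-enyloxy}-3-ethenylphenyl]phenyl}prop-2-en-1-ol
Product: 19 (E)-3-{4,5-bis(benzyloxy)-2-[2,6-bis(benzyloxy)-4-{(1S)-1-[3,4-bis(benzyloxy)phenyl]prop-2-enyloxy}-3-ethenylphenyl]phenyl}prop-2-enyl methyl carbonate
Conditions: ClCO2Me, pyridine, CH2Cl2, 0 °C
Reagents that add atoms: methyl chloroformate, COC(=O)Cl
Why: Carbonate formation under mildly basic conditions converts the ring B side chain into the allylic electrophile without stressing the acid-labile ring D ether.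

Step 16
Reactants: 19 (E)-3-{4,5-bis(benzyloxy)-2-[2,6-bis(benzyloxy)-4-{(1S)-1-[3,4-bis(benzyloxy)phenyl]prop-2-enyloxy}-3-ethenylphenyl]phenyl}prop-2-enyl methyl carbonate; 7 3,5-bis(benzyloxy)-2-ethenylphenol
Product: 20 3,5-bis(benzyloxy)-2-ethenylphenyl (1S)-1-{4,5-bis(benzyloxy)-2-[2,6-bis(benzyloxy)-4-{(1S)-1-[3,4-bis(benzyloxy)phenyl]prop-2-enyloxy}-3-ethenylphenyl]phenyl}prop-2-enyl ether
Conditions: [Ir(cod)Cl]2 (4 mol%), L (8 mol%), pre-activated with n-PrNH2; K3PO4, THF, 50 °C, stopped at full conversion of 19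
Reagents that add atoms: none
Why: A second iridium-catalysed asymmetric allylic etherification, with the ortho-methoxyaryl ligand chosen because it is the one suited to ortho-substituted cinnamyl carbonates, lets the phenoxide of 7 attack the benzylic terminus under catalyst control to set the (S) centre that becomes C2 of ring C; the carbonate ionises far faster than the existing aryl ether, and any minor diastereomer from imperfect induction in either step can be removed here.

Step 17
Reactants: 20 3,5-bis(benzyloxy)-2-ethenylphenyl (1S)-1-{4,5-bis(benzyloxy)-2-[2,6-bis(benzyloxy)-4-{(1S)-1-[3,4-bis(benzyloxy)phenyl]prop-2-enyloxy}-3-ethenylphenyl]phenyl}prop-2-enyl ether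
Product: 21 (2S)-5,7-bis(benzyloxy)-2-{4,5-bis(benzyloxy)-2-[(2S)-5,7-bis(benzyloxy)-2-[3,4-bis(benzyloxy)phenyl]-2H-chromen-6-yl]phenyl}-2H-chromene
Conditions: second-generation Grubbs catalyst RuCl2(=CHPh)(PCy3)(H2IMes) (10 mol%), 1,4-benzoquinone (20 mol%), CH2Cl2 (0.005 M), 40 °C
Reagents that add atoms: none
Why: The ruthenium benzylidene first exchanges onto each monosubstituted allyl-ether alkene, the new alkylidene adds in a [2+2] sense to the styrene held ortho on the same arene, and cycloreversion of the ruthenacyclobutane forms C3=C4 and releases a methylidene that leaves as ethylene. The closest known reaction is ring-closing metathesis of 2-vinylaryl 1-arylallyl ethers to 2-aryl-2H-chromenes, run here at two sites of one molecule. Ring C closes on ring A and ring F on ring D, each as a six-membered ring by joining C3 to C4 of a 1,7-diene whose ends sit on adjacent carbons of the arene. No stereocentre is created: the two C2 centres are spectators and keep the (S) configuration set in steps 14 and 16. The step needs pairing selectivity (six-membered closure within each diene pair, no macrocycle or oligomer across the biaryl) and freedom from ruthenium hydride isomerisation of the allyl ethers to enol ethers, which would erase C2. The ortho placement of each alkene pair, high dilution, a short reaction time at 40 °C and 1,4-benzoquinone as hydride scavenger are expected to secure both.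

Step 18
Reactants: 21 (2S)-5,7-bis(benzyloxy)-2-{4,5-bis(benzyloxy)-2-[(2S)-5,7-bis(benzyloxy)-2-[3,4-bis(benzyloxy)phenyl]-2H-chromen-6-yl]phenyl}-2H-chromene
Product: 23 (2R,3S)-5,7-bis(benzyloxy)-2-{4,5-bis(benzyloxy)-2-[(2R,3S)-5,7-bis(benzyloxy)-2-[3,4-bis(benzyloxy)phenyl]-3-hydroxychroman-6-yl]phenyl}chroman-3-ol, via bis(3-boranyl) adduct 22 (not isolated)
Conditions: BH3·THF (excess), THF, 0 °C → rt; then NaOH, H2O2, 0 °C → rt
Reagents that add atoms: hydrogen peroxide, OO
Why: In this hydroboration–oxidation of flav-3-enes, borane adds syn across each C3=C4 from the face opposite the C2 aryl group with boron on C3 (away from the electron-rich benzylic C4 and next to the inductively withdrawing O1–C2), and oxidation with retention should give both 2,3-trans (3S) alcohols.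

Step 19
Reactants: 23 (2R,3S)-5,7-bis(benzyloxy)-2-{4,5-bis(benzyloxy)-2-[(2R,3S)-5,7-bis(benzyloxy)-2-[3,4-bis(benzyloxy)phenyl]-3-hydroxychroman-6-yl]phenyl}chroman-3-ol
Product: 24 (2R,3S)-2-{2-[(2R,3S)-2-(3,4-dihydroxyphenyl)-3,5,7-trihydroxychroman-6-yl]-4,5-dihydroxyphenyl}chromane-3,5,7-triol (target CNP0125771.1)
Conditions: H2 (1 atm), Pd(OH)2/C, THF/MeOH, rt, degassed solvents
Reagents that add atoms: none
Why: Catalytic hydrogenolysis removes all eight benzyl ethers under neutral conditions, under which the O1–C2 bonds and the C2/C3 centres of flavan-3-ols are known to survive.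

**Compound list**

1 | 3,4-bis(benzyloxy)benzaldehyde (commercial) | O=Cc1ccc(OCc2ccccc2)c(OCc2ccccc2)c1 | starting material
2 | ethyl (E)-3-[3,4-bis(benzyloxy)phenyl]prop-2-enoate | CCOC(=O)/C=C/c1ccc(OCc2ccccc2)c(OCc2ccccc2)c1 | intermediate
3 | (E)-3-[3,4-bis(benzyloxy)phenyl]prop-2-en-1-ol | OC/C=C/c1ccc(OCc2ccccc2)c(OCc2ccccc2)c1 | intermediate
4 | (E)-3-[3,4-bis(benzyloxy)phenyl]prop-2-enyl methyl carbonate (ring E carbonate) | COC(=O)OC/C=C/c1ccc(OCc2ccccc2)c(OCc2ccccc2)c1 | intermediate
5 | 3,5-bis(benzyloxy)phenol (commercial) | Oc1cc(OCc2ccccc2)cc(OCc2ccccc2)c1 | starting material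
6 | 2,4-bis(benzyloxy)-6-hydroxybenzaldehyde | O=Cc1c(O)cc(OCc2ccccc2)cc1OCc3ccccc3 | intermediate
7 | 3,5-bis(benzyloxy)-2-ethenylphenol (ring A vinylphenol) | C=Cc1c(O)cc(OCc2ccccc2)cc1OCc3ccccc3 | intermediate
8 | [3,5-bis(benzyloxy)phenoxy]tri(propan-2-yl)silane | CC(C)[Si](C(C)C)(C(C)C)Oc1cc(OCc2ccccc2)cc(OCc2ccccc2)c1 | intermediate
9 | 2,6-bis(benzyloxy)-4-(triisopropylsilyloxy)phenyllithium (not isolated, step 7) | [Li]c1c(OCc2ccccc2)cc(O[Si](C(C)C)(C(C)C)C(C)C)cc1OCc3ccccc3 | intermediate
10 | 2-[2,6-bis(benzyloxy)-4-(triisopropylsilyloxy)phenyl]-4,4,5,5-tetramethyl-1,3,2-dioxaborolane (ring D boronate) | CC1(C)OB(OC1(C)C)c1c(OCc2ccccc2)cc(O[Si](C(C)C)(C(C)C)C(C)C)cc1OCc3ccccc3 | intermediate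
11 | 4,5-bis(benzyloxy)-2-bromobenzaldehyde | O=Cc1cc(OCc2ccccc2)c(OCc2ccccc2)cc1Br | intermediate
12 | ethyl (E)-3-[4,5-bis(benzyloxy)-2-bromophenyl]prop-2-enoate | CCOC(=O)/C=C/c1cc(OCc2ccccc2)c(OCc2ccccc2)cc1Br | intermediate
13 | ethyl (E)-3-{4,5-bis(benzyloxy)-2-[2,6-bis(benzyloxy)-4-(triisopropylsilyloxy)phenyl]phenyl}prop-2-enoate (not isolated, step 10) | CCOC(=O)/C=C/c1cc(OCc2ccccc2)c(OCc2ccccc2)cc1-c1c(OCc2ccccc2)cc(O[Si](C(C)C)(C(C)C)C(C)C)cc1OCc3ccccc3 | intermediate
14 | ethyl (E)-3-{4,5-bis(benzyloxy)-2-[2,6-bis(benzyloxy)-4-hydroxyphenyl]phenyl}prop-2-enoate | CCOC(=O)/C=C/c1cc(OCc2ccccc2)c(OCc2ccccc2)cc1-c1c(OCc2ccccc2)cc(O)cc1OCc3ccccc3 | intermediate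
15 | ethyl (E)-3-{4,5-bis(benzyloxy)-2-[2,6-bis(benzyloxy)-3-formyl-4-hydroxyphenyl]phenyl}prop-2-enoate | CCOC(=O)/C=C/c1cc(OCc2ccccc2)c(OCc2ccccc2)cc1-c1c(OCc2ccccc2)cc(O)c(C=O)c1OCc3ccccc3 | intermediate
16 | ethyl (E)-3-{4,5-bis(benzyloxy)-2-[2,6-bis(benzyloxy)-3-ethenyl-4-hydroxyphenyl]phenyl}prop-2-enoate | CCOC(=O)/C=C/c1cc(OCc2ccccc2)c(OCc2ccccc2)cc1-c1c(OCc2ccccc2)cc(O)c(C=C)c1OCc3ccccc3 | intermediate
17 | (E)-3-{4,5-bis(benzyloxy)-2-[2,6-bis(benzyloxy)-3-ethenyl-4-hydroxyphenyl]phenyl}prop-2-en-1-ol | OC/C=C/c1cc(OCc2ccccc2)c(OCc2ccccc2)cc1-c1c(OCc2ccccc2)cc(O)c(C=C)c1OCc3ccccc3 | intermediate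
18 | (E)-3-{4,5-bis(benzyloxy)-2-[2,6-bis(benzyloxy)-4-{(1S)-1-[3,4-bis(benzyloxy)phenyl]prop-2-enyloxy}-3-ethenylphenyl]phenyl}prop-2-en-1-ol | OC/C=C/c1cc(OCc2ccccc2)c(OCc2ccccc2)cc1-c1c(OCc2ccccc2)cc(O[C@@H](C=C)c2ccc(OCc3ccccc3)c(OCc3ccccc3)c2)c(C=C)c1OCc4ccccc4 | intermediate
19 | methyl carbonate of 18 | COC(=O)OC/C=C/c1cc(OCc2ccccc2)c(OCc2ccccc2)cc1-c1c(OCc2ccccc2)cc(O[C@@H](C=C)c2ccc(OCc3ccccc3)c(OCc3ccccc3)c2)c(C=C)c1OCc4ccccc4 | intermediate
20 | tetraene, bis(ortho-vinylaryl (S)-1-arylallyl ether) of the biaryl core | C=Cc1c(OCc2ccccc2)cc(OCc2ccccc2)cc1O[C@H](c1cc(OCc2ccccc2)c(OCc2ccccc2)cc1-c1c(OCc2ccccc2)cc(O[C@@H](C=C)c2ccc(OCc3ccccc3)c(OCc3ccccc3)c2)c(C=C)c1OCc4ccccc4)C=C | intermediate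
21 | octa-O-benzyl (2S,2S)-bis(flav-3-ene) | C(c1ccccc1)Oc1cc(OCc2ccccc2)c2c(c1)O[C@H](c1cc(OCc3ccccc3)c(OCc3ccccc3)cc1-c1c(OCc3ccccc3)cc4c(c1OCc1ccccc1)C=C[C@@H](c1ccc(OCc5ccccc5)c(OCc5ccccc5)c1)O4)C=C2 | intermediate
22 | bis(3-boranyl) adduct of 21 (not isolated, step 18) | C(c1ccccc1)Oc1cc(OCc2ccccc2)c2c(c1)O[C@H](c1cc(OCc3ccccc3)c(OCc3ccccc3)cc1-c1c(OCc3ccccc3)cc4c(c1OCc1ccccc1)C[C@H](B)[C@@H](c1ccc(OCc5ccccc5)c(OCc5ccccc5)c1)O4)[C@@H](B)C2 | intermediate
23 | octa-O-benzyl (2R,3S,2R,3S)-bis(flavan-3-ol) | C(c1ccccc1)Oc1cc(OCc2ccccc2)c2c(c1)O[C@H](c1cc(OCc3ccccc3)c(OCc3ccccc3)cc1-c1c(OCc3ccccc3)cc4c(c1OCc1ccccc1)C[C@H](O)[C@@H](c1ccc(OCc5ccccc5)c(OCc5ccccc5)c1)O4)[C@@H](O)C2 | intermediate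
24 | CNP0125771.1, (2R,3S)-2-{2-[(2R,3S)-2-(3,4-dihydroxyphenyl)-3,5,7-trihydroxychroman-6-yl]-4,5-dihydroxyphenyl}chromane-3,5,7-triol | Oc1cc(O)c2c(c1)O[C@H](c1cc(O)c(O)cc1-c1c(O)cc3c(c1O)C[C@H](O)[C@@H](c1ccc(O)c(O)c1)O3)[C@@H](O)C2 | target

**Step count and risks**

Total: 19 steps. Longest linear sequence: 12 steps (1 → 11 → 12 → 14 → 15 → 16 → 17 → 18 → 19 → 20 → 21 → 23 → 24; the branch from 5 through 8 and 10 is equally long).

Steps most likely to fail:

1. Step 16. The allyliridium species must form next to a bulky ortho aryl group (ring D with two flanking benzyloxy groups) and be attacked at that hindered terminus. Slow turnover, loss of branched selectivity or of enantioselectivity, and re-ionisation of the ring D ether during a long reaction are the likely failure processes. Fallback: the O1–C2 bond of ring C is made by SN2 displacement instead. Setting out from 18, Sharpless asymmetric epoxidation (Ti(Oi-Pr)4, L-(+)-diethyl tartrate, t-BuOOH, 4 Å sieves, CH2Cl2, −20 °C; only the allylic alcohol alkene reacts) would give the (2S,3S)-epoxy alcohol F1, used crude because of its acid lability. Iodination (I2, PPh3, imidazole) would give the epoxy iodide F2, and zinc dust in ethanol would open it reductively to the (R)-1-arylprop-2-en-1-ol F3. Mitsunobu etherification of F3 with 7 (PPh3, DIAD, toluene, 0 °C) with inversion comes back to the route at 20.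

2. Step 12. The aldehyde of 15 is chelated, doubly ortho-substituted and electron-rich, so olefination may be slow enough for the excess ylide to add to the cinnamate or to stall. Fallback: the vinyl group is introduced by cross-coupling. Setting out from 14, N-iodosuccinimide (1.0 equiv, CH2Cl2, −40 °C) would give the mono-ortho-iodophenol F4 (the two ortho positions are equivalent). Suzuki–Miyaura vinylation with potassium vinyltrifluoroborate (PdCl2(dppf), Cs2CO3, THF/H2O, 70 °C) comes back at 16, bypassing 15.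

3. Step 10. Protodeboronation of the 2,6-dialkoxyaryl boronate in the aqueous base may outrun transmetalation to the hindered arylpalladium bromide. Fallback: the ring D nucleophile is changed from boron to zinc. Setting out from 8, lithiation as in step 7 to 9 and addition of ZnCl2 would give the arylzinc chloride F5. Negishi coupling with 12 (Pd(OAc)2/SPhos, THF, 60 °C, anhydrous and base-free) would give 13, and Bu4NF then comes back to the route at 14.

**Further compounds**

F1 | step 16 | (2S,3S)-epoxy alcohol from 18 | OC[C@@H]1O[C@H]1c1cc(OCc2ccccc2)c(OCc2ccccc2)cc1-c1c(OCc2ccccc2)cc(O[C@@H](C=C)c2ccc(OCc3ccccc3)c(OCc3ccccc3)c2)c(C=C)c1OCc4ccccc4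
F2 | step 16 | (2R,3S)-epoxy iodide (same spatial arrangement as F1) | IC[C@@H]1O[C@H]1c1cc(OCc2ccccc2)c(OCc2ccccc2)cc1-c1c(OCc2ccccc2)cc(O[C@@H](C=C)c2ccc(OCc3ccccc3)c(OCc3ccccc3)c2)c(C=C)c1OCc4ccccc4
F3 | step 16 | (1R)-1-arylprop-2-en-1-ol on ring B, ring D (S)-ether unchanged | O[C@H](C=C)c1cc(OCc2ccccc2)c(OCc2ccccc2)cc1-c1c(OCc2ccccc2)cc(O[C@@H](C=C)c2ccc(OCc3ccccc3)c(OCc3ccccc3)c2)c(C=C)c1OCc4ccccc4
F4 | step 12 | ethyl (E)-3-{4,5-bis(benzyloxy)-2-[2,6-bis(benzyloxy)-4-hydroxy-3-iodophenyl]phenyl}prop-2-enoate | CCOC(=O)/C=C/c1cc(OCc2ccccc2)c(OCc2ccccc2)cc1-c1c(OCc2ccccc2)cc(O)c(I)c1OCc3ccccc3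
F5 | step 10 | [2,6-bis(benzyloxy)-4-(triisopropylsilyloxy)phenyl]zinc chloride | Cl[Zn]c1c(OCc2ccccc2)cc(O[Si](C(C)C)(C(C)C)C(C)C)cc1OCc3ccccc3
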